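**Retrosynthetic overview**
- Last operations: global O-debenzylation, preceded by re-oxidation of a flavan-4-ol to the flavanone C4 ketone. The ketone is masked as the alcohol so the base-labile flavanone cannot ring-open during biaryl coupling.
- Biaryl bond (flavanone C3' to flavone C8''): late Suzuki coupling of an 8-iodoflavone half with an arylboronate flavan-4-ol half.
- Flavanone ring and its only stereocentre (C2, S): enantioselective intramolecular oxa-Michael addition of a 2'-hydroxyaryl alkylidene β-ketoester (made by Knoevenagel condensation), then decarboxylation.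
- Flavone ring: chalcone, then oxa-Michael/oxidative cyclisation (I2/DMSO), then C8 iodination.
- Both A-rings come from one dibenzylated phloroacetophenone. The two pyranone rings are built in parallel branches, then joined.

Assumption 1: the target SMILES defines only C2 (S); the 3'–8'' biaryl axis is treated as not stereodefined and is not controlled.
Assumption 2: the quinidine-derived thiourea is taken to give the (2S) series; I am not certain of this sense, and if it is reversed the quinine-derived pseudo-enantiomer is used (check by chiral HPLC and CD).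

**Branch A: iodoflavone**

Step 1
Reactants: 1, 2',4',6'-trihydroxyacetophenone
Product: 2, 1-[2,4-bis(benzyloxy)-6-hydroxyphenyl]ethan-1-one
Conditions: BnBr (2.05 equiv), K2CO3, DMF, 0 °C to rt
Reagents that add atoms: benzyl bromide, BrCc1ccccc1
Why: Williamson etherification alkylates the 4-OH and one ortho-OH, while the remaining ortho-OH is hydrogen-bonded to the ketone and stays free.

Step 2
Reactants: 2; 3, 4-methoxybenzaldehyde
Product: 4, (E)-1-[2,4-bis(benzyloxy)-6-hydroxyphenyl]-3-(4-methoxyphenyl)prop-2-en-1-one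
Conditions: 50% aq. KOH, EtOH, rt, 48 h
Reagents that add atoms: none
Why: Claisen–Schmidt aldol condensation gives the E-chalcone, and the benzyl ethers are stable to hydroxide.

Step 3
Reactants: 4
Product: 5, 5,7-bis(benzyloxy)-2-(4-methoxyphenyl)-4H-chromen-4-one
Conditions: I2 (10 mol%), DMSO, 130 °C
Reagents that add atoms: none
Why: intramolecular oxa-Michael closure of the 2'-hydroxychalcone followed by iodine/DMSO dehydrogenation gives the flavone.

Step 4
Reactants: 5
Product: 6, 5,7-bis(benzyloxy)-8-iodo-2-(4-methoxyphenyl)-4H-chromen-4-one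
Conditions: NIS (1.1 equiv), TFA (0.2 equiv), MeCN/CH2Cl2, rt, dark
Reagents that add atoms: N-iodosuccinimide, O=C1CCC(=O)N1I
Why: electrophilic aromatic iodination of 5,7-dialkoxyflavones goes to C8 (para to the 5-OR, ortho to the 7-OR), and C6 is crowded between two OBn groups.

**Branch B: enantioenriched flavan-4-ol boronate**

Step 5
Reactants: 7, 3-bromo-4-methoxybenzaldehyde
Product: 8, 4-methoxy-3-(4,4,5,5-tetramethyl-1,3,2-dioxaborolan-2-yl)benzaldehyde
Conditions: B2pin2 (1.1 equiv), Pd(dppf)Cl2 (3 mol%), KOAc, dioxane, 85 °C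
Reagents that add atoms: bis(pinacolato)diboron, CC1(C)OB(OC1(C)C)B1OC(C)(C)C(C)(C)O1
Why: Miyaura borylation of the aryl bromide tolerates the aldehyde.

Step 6
Reactants: 2
Product: 9, tert-butyl 3-[2,4-bis(benzyloxy)-6-hydroxyphenyl]-3-oxopropanoate
Conditions: LiHMDS (3.2 equiv), THF, −78 °C; Boc2O (1.1 equiv), −78 to 0 °C; aq. NH4Cl
Reagents that add atoms: di-tert-butyl dicarbonate, CC(C)(C)OC(=O)OC(=O)OC(C)(C)C
Why: Claisen-type C-acylation of the phenoxide/enolate dianion (any O-Boc transfers O to C) gives the β-ketoester, and the tert-butyl ester resists lactonisation to a 4-hydroxycoumarin.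

Step 7
Reactants: 9; 8
Product: 10, tert-butyl 2-[2,4-bis(benzyloxy)-6-hydroxybenzoyl]-3-[4-methoxy-3-(pinacolboryl)phenyl]prop-2-enoate (E/Z mixture, no stereocentre)
Conditions: piperidine (20 mol%), AcOH (20 mol%), 4 Å MS, toluene, rt
Reagents that add atoms: none
Why: Knoevenagel condensation under buffered conditions gives the doubly activated Michael acceptor while limiting premature racemic cyclisation.

Step 8 (key ring closure)
Reactants: 10
Product: 11, (2S)-5,7-bis(benzyloxy)-2-[4-methoxy-3-(pinacolboryl)phenyl]-2,3-dihydro-4H-chromen-4-one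
Conditions: 9-amino-9-deoxy-epi-quinidine 3,5-bis(trifluoromethyl)phenyl thiourea (10 mol%), toluene, −25 °C; then anhydrous TsOH (1.2 equiv), 80 °C, one pot
Reagents that add atoms: none
Why: enantioselective 6-endo intramolecular oxa-Michael addition, in which the thiourea binds the β-ketoester and the quinuclidine delivers the phenol to one face to set C2 as S; acid then removes the tert-butyl ester and decarboxylates without reopening the ring.

Step 9
Reactants: 11
Product: 12, (2S,4S)-5,7-bis(benzyloxy)-2-[4-methoxy-3-(pinacolboryl)phenyl]chroman-4-ol (2,4-cis major)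
Conditions: NaBH4, THF/EtOH, 0 °C, 30 min; aq. NH4Cl
Reagents that add atoms: none
Why: fast 1,2-reduction removes the enolisable ketone so C2 cannot be scrambled by retro-oxa-Michael opening in the basic coupling; the C4 configuration is temporary and any trans epimer converges at Step 11.

**Union and end game**

Step 10
Reactants: 6; 12 (1.3 equiv)
Product: 13, 5,7-bis(benzyloxy)-8-{5-[(2S,4S)-5,7-bis(benzyloxy)-4-hydroxychroman-2-yl]-2-methoxyphenyl}-2-(4-methoxyphenyl)-4H-chromen-4-one
Conditions: Pd(OAc)2 (5 mol%), SPhos (10 mol%), K3PO4, toluene/H2O (10:1), 80 °C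
Reagents that add atoms: none
Why: Suzuki–Miyaura coupling with a bulky biaryl phosphine forms the tri-ortho-substituted biaryl, and the flavan-4-ol has no acidic C–H through which base could open the ring.

Step 11
Reactants: 13
Product: 14, 5,7-bis(benzyloxy)-8-{5-[(2S)-5,7-bis(benzyloxy)-4-oxochroman-2-yl]-2-methoxyphenyl}-2-(4-methoxyphenyl)-4H-chromen-4-one
Conditions: Dess–Martin periodinane (1.3 equiv), NaHCO3, CH2Cl2, 0 °C to rt
Reagents that add atoms: none
Why: buffered, non-basic Dess–Martin oxidation of the benzylic alcohol restores the flavanone ketone without touching C2.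

Step 12
Reactants: 14
Product: 15, 2,3-dihydro-4',4'''-di-O-methylamentoflavone (target, 2S)
Conditions: H2 (1 atm), 10% Pd/C, THF/MeOH, rt, stopped after uptake of 4 equiv
Reagents that add atoms: none
Why: neutral hydrogenolysis cleaves the four aryl benzyl ethers and leaves the two aryl methyl ethers, the flavone C2=C3 bond and the base-sensitive (2S)-flavanone intact.

**Compound list**
1 | 2',4',6'-trihydroxyacetophenone | CC(=O)c1c(O)cc(O)cc1O | starting material
2 | 1-[2,4-bis(benzyloxy)-6-hydroxyphenyl]ethan-1-one | CC(=O)c1c(O)cc(OCc2ccccc2)cc1OCc1ccccc1 | intermediate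
3 | 4-methoxybenzaldehyde | COc1ccc(C=O)cc1 | starting material
4 | (E)-2'-hydroxy-4',6'-bis(benzyloxy)-4-methoxychalcone | COc1ccc(/C=C/C(=O)c2c(O)cc(OCc3ccccc3)cc2OCc2ccccc2)cc1 | intermediate
5 | 5,7-bis(benzyloxy)-4'-methoxyflavone | COc1ccc(-c2cc(=O)c3c(OCc4ccccc4)cc(OCc4ccccc4)cc3o2)cc1 | intermediate
6 | 5,7-bis(benzyloxy)-8-iodo-4'-methoxyflavone | COc1ccc(-c2cc(=O)c3c(OCc4ccccc4)cc(OCc4ccccc4)c(I)c3o2)cc1 | intermediate
7 | 3-bromo-4-methoxybenzaldehyde | COc1ccc(C=O)cc1Br | starting material
8 | 4-methoxy-3-(pinacolboryl)benzaldehyde | COc1ccc(C=O)cc1B1OC(C)(C)C(C)(C)O1 | intermediate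
9 | tert-butyl 3-[2,4-bis(benzyloxy)-6-hydroxyphenyl]-3-oxopropanoate | CC(C)(C)OC(=O)CC(=O)c1c(O)cc(OCc2ccccc2)cc1OCc1ccccc1 | intermediate
10 | alkylidene β-ketoester (E/Z mixture) | COc1ccc(C=C(C(=O)OC(C)(C)C)C(=O)c2c(O)cc(OCc3ccccc3)cc2OCc2ccccc2)cc1B1OC(C)(C)C(C)(C)O1 | intermediate
11 | (2S)-5,7-bis(benzyloxy)-3'-(pinacolboryl)-4'-methoxyflavanone | COc1ccc([C@@H]2CC(=O)c3c(OCc4ccccc4)cc(OCc4ccccc4)cc3O2)cc1B1OC(C)(C)C(C)(C)O1 | intermediate
12 | (2S,4S)-flavan-4-ol boronate | COc1ccc([C@@H]2C[C@H](O)c3c(OCc4ccccc4)cc(OCc4ccccc4)cc3O2)cc1B1OC(C)(C)C(C)(C)O1 | intermediate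
13 | tetra-O-benzyl flavan-4-ol–flavone biaryl | COc1ccc(-c2cc(=O)c3c(OCc4ccccc4)cc(OCc4ccccc4)c(-c4cc([C@@H]5C[C@H](O)c6c(OCc7ccccc7)cc(OCc7ccccc7)cc6O5)ccc4OC)c3o2)cc1 | intermediate
14 | tetra-O-benzyl-(2S)-2,3-dihydro-4',4'''-di-O-methylamentoflavone | COc1ccc(-c2cc(=O)c3c(OCc4ccccc4)cc(OCc4ccccc4)c(-c4cc([C@@H]5CC(=O)c6c(OCc7ccccc7)cc(OCc7ccccc7)cc6O5)ccc4OC)c3o2)cc1 | intermediate
15 | (2S)-2,3-dihydro-4',4'''-di-O-methylamentoflavone | COc1ccc(-c2cc(=O)c3c(O)cc(O)c(-c4cc([C@@H]5CC(=O)c6c(O)cc(O)cc6O5)ccc4OC)c3o2)cc1 | target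

**Totals**
- Total steps: 12.
- Longest linear sequence: 8 steps (1, 6, 7, 8, 9, 10, 11, 12), which is two thirds of the total. The other two branches are 7 steps each.

**Three steps most likely to fail**
1. Step 8. The ee may be low on this 6'-benzyloxy substrate, and the aryl boronate may partly protodeboronate under TsOH. Fallback: cyclise 10 racemically (Et3N, then TsOH) and move stereocontrol to the reduction. A Noyori Ru–TsDPEN transfer-hydrogenation kinetic resolution of racemic 11 reduces only the (2S)-ketone and gives (2S,4S)-12 directly.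
2. Step 10. The hindered coupling may suffer protodeboronation of the ortho-methoxy arylboronate or deiodination of 6. Fallback: couple 6 with aldehyde 8 first, then build the flavanone on the resulting biaryl aldehyde by Knoevenagel condensation with 9 and the same asymmetric oxa-Michael/decarboxylation. This is more linear but needs no Step 9/11 redox detour.
3. Step 4. Iodination may give C6/C8 mixtures or over-iodination. Fallback: iodinate acetophenone 2 ortho to the chelated phenol (BnMe3N·ICl2), confirm the regiochemistry on that small molecule, then carry the iodide through chalcone formation and I2/DMSO cyclisation so it ends up at C8.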